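**The question.** If a closed, stirred, isothermal flask receives the charge of the oak run but twice its impurity, what stands in it after 30 h?

| flask | free monomer | transfer agent | initiator | impurity | remark | time |
|---|---|---|---|---|---|---|
| oak | 0.020 M | 0.60 mM | 100 µM | 0.065 mM | run made earlier |  |
| flask | 0.020 M | 0.600 mM | 100 µM | 0.13 mM |  | 30 h |

oak run (percent of the free monomer charged)

| time / h | monomer in chains / % | free monomer / % |
|---|---|---|
| 1.50 | 45.7 | 55.3 |
| 3.00 | 69.1 | 30.2 |
| 5.00 | 85.1 | 14.8 |
| 6.00 | 89.5 | 10.1 |

(readings scatter by 0.5 percentage points)

- average number of monomer units in a chain (chains begun, living or dead) at 30 h
- part of the free monomer that has reacted at 30 h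

- the average divides the monomer in chains by the number of chains begun, living and dead together
- the earlier runs do not show the number of chains; that part of a forecast is a guess
- no earlier run changes the charge of impurity; that part of a forecast is a guess

**First instants.** Suppose each chain begun costs one initiator. Then 0.020 M of free monomer over 100 µM of initiator gives 200 units, the monomer-per-initiator ratio, and dp equals this ratio times the part reacted, divided by the share of initiator that begins a chain. In this flask the impurity charge stands above the initiator charge, whereas in the oak run it stood below. If impurity destroys initiator, it competes with free monomer from the start and lowers that share, but no earlier run measures this.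

**The middle.** In the oak run, free monomer falls with a nearly steady constant, read at the last point as 0.382 h⁻¹, a half-life of 1.81 h. A steady constant suggests a steady [living end], so the decay in the oak run reads as pseudo-first-order. If [living end] stands lower in this flask, free monomer should fall more slowly there.

**The end.** The time of 30 h is longer than the oak half-life and spans 16.6 of them, so this flask has room to run slower and still approach full reaction. The dp then stands near the ratio divided by the share, so at 200 or above, by a guessed factor.

**The forecast.** It gives dp 34 (27 to 45) and c 99.9 % (90 % to 100 %), holding that “the transfer agent probably keeps the active pool going”. Its dp stands below the ratio, and there the reckoning above differs from it.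

**The flask.** The simulation gives dp 758 and c 98.6 %.

    free monomer + initiator → living end + monomer in chains (k = 0.232 M⁻¹ s⁻¹)
    free monomer + living end → monomer in chains + living end, rate k2*[living end]*[free monomer] (k = 2.45 M⁻¹ s⁻¹)
    living end + transfer agent → dead chain (kL = 0.0166 M⁻¹ s⁻¹)
    initiator + impurity → spent initiator A (k = 147 M⁻¹ s⁻¹)
    free monomer + initiator → spent initiator B (k = 0.00823 M⁻¹ s⁻¹)

**The split.** At the charge, impurity takes initiator at 0.0191 s⁻¹, faster than free monomer takes it at 0.00464 s⁻¹, and this flask ends with 7.31 × 10⁻⁵ M of spent initiator A. Set against the ratio of 200, its dp gives a share of 26.0 %. A neighbour flask with 2.2 × 10⁻⁴ M of impurity has the same ratio, which with its reacted part gives 183 units per initiator charged. Its computed dp is 1200 at c 91.6 %, so its share is 15.2 %, lower than this flask's.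

The numbers in the tables stem from a simulated flask from invented constants.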